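The numbers were drawn at random within sensible limits; no experiment stands behind them.

If the average chain in this flask is to stay short of the wanted length by the end of the run, something in the charges and constants below has to keep free monomer out of the chains.

free monomer 0.40 M; protic impurity 8.00 mM; initiator 4.0 mM; time 4.0 h

    free monomer + initiator → living end + monomer in chains (k1 = 0.11 L mol⁻¹ min⁻¹)
    free monomer + living end → monomer in chains + living end, rate k2*[living end]*[free monomer] (k2 = 5.6 L mol⁻¹ min⁻¹)
    monomer in chains + living end → free monomer + living end, rate k3*[living end] as long as [monomer in chains] is above zero (k3 = 0.22 min⁻¹)
    protic impurity + free monomer → quenched substrate (k4 = 1.4 L mol⁻¹ min⁻¹)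

- the average divides the monomer in chains by the number of chains begun, living and dead together
- run time (flask): 4.0 h

* whether the average number of monomer units in a chain (chains begun, living or dead) reaches 30 by 4.0 h (no / yes)
* average number of monomer units in a chain (chains begun, living or dead) at 4.0 h

Counted in fractions of the charged free monomer, the wanted length needs 30.0 % of the charge in chains even with every chain begun, and step 4 can take 2.00 % into quenched substrate, so the answer no asks for a free share of at least 68.0 % at the end. Steps 2 and 3 both run in proportion to the living end, which therefore cancels from their balance, and free monomer stops falling at the ceiling share, the equilibrium monomer level, of 9.82 %, far less than that demand. The ceiling length, the charge less quenched substrate and ceiling share, divided over every chain begun, is 88.2. Time is no obstacle either, since with living ends equal to the initiator charge the excess of free monomer over its ceiling halves in 30.9 min, which is less than the 4.0 h allowed.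

Going round once more, the ceiling share goes back into step 1, where it gives the initiator a half-life of 2.67 h, and with the excess of free monomer over its ceiling counted as well, still at living ends equal to the initiator charge, this estimate leaves about 6.27 % of the initiator unbegun at 4.0 h and raises the length to 94.1. This reckoning therefore says yes, with a length between those two figures.

The forecast says yes and 90, holding that “the monomer has fallen close to its ceiling value”.

The simulation gives yes and 89.9. Step 4 brought the protic impurity to 0 % by 0.400 h, leaving 2.00 % as quenched substrate, while steps 1 and 2 carried the average past the wanted length at 0.457 h, with 21.9 % of the free monomer reacted. Step 2 then ran against step 3 as initiator fell to 2.84 % and free monomer to 10.7 % at 4.00 h, and at 40.0 h the flask held free monomer at 9.82 %, initiator at 0 % and 88.2 units per chain, against a ceiling length of 88.2.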